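Atoms carry ligustilide numbering: lower half C1–C8 (ring A butenolide, ring B cyclohexene), upper half C1'–C8' (ring C cyclohexene, ring D enol lactone); the cyclobutane is C6, C7, C3a', C7a'.
Cuts: ring C at its alkene C6'=C7' (reductive coupling of a dialdehyde); C7a'–C7' (lactone enolate alkylation); cyclobutane bonds C7–C3a' and C6–C7a' ([2+2]); ring D through an alkynoic acid (C8' by homologation, propyl by cross-coupling); ring A through an enynoic acid (C3a–C3 by Sonogashira coupling).
Forward: a resolved cyclohexene ester (ring B, from 2-methoxybenzoic acid) and a menthyl-acetal butenolide carrying the C4'–C6' arm give the cyclobutane by photocycloaddition; C7' is added, ring C is closed, ring D is rebuilt as the E-enol lactone, and ring A is closed last as the Z-butenolide.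
Enabling feature: C6' and C7' end two arms held cis on the C3a'–C7a' bond, on the cyclobutane face opposite ring D; C7' is 1,3 to the lactone carbonyl C1' and C6' is 1,5 to C3', so both are natural acceptor (aldehyde) carbons and only a reductive, like-polarity union joins them; C7a' is quaternary, so the aldehyde cannot enolise and the alkene cannot migrate.
Stereochemistry: C6, C7, C3a', C7a' come from the exo [2+2], steered by two disposable centres (C7a of the ester and the acetal carbon C3'); C7' enters with ring-enforced retention; E (ring D) from anti iodolactonisation then Negishi coupling; Z (ring A) from anti oxy-metalation and protonolysis.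

Key step: step 11

Assumption: the enantiomer of 1-phenylethylamine whose less soluble salt with acid 3 contains the (6R)-acid is fixed in a first screen, and the C5 epimers of acetal 11 are taken to be separable.

Step 1
Reactants: 1 2-methoxybenzoic acid
Product: 2 rac-2-methoxycyclohexa-2,5-diene-1-carboxylic acid
Conditions: Li, NH3(l), THF, −78 °C; NH4Cl; cold work-up at pH 4–5
Reagents that add atoms: none
Why: Birch reduction of the benzoate gives the 1,4-dihydro acid (protonation at C1 and C4), leaving an enol ether and an isolated cis alkene; the new centre is racemic.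

Step 2
Reactants: 2 rac-2-methoxycyclohexa-2,5-diene-1-carboxylic acid
Product: 3 rac-1,4-dioxaspiro[4.5]dec-7-ene-6-carboxylic acid
Conditions: HOCH2CH2OH (5 equiv), PPTS (cat.), CH2Cl2, 0 °C to rt
Reagents that add atoms: ethane-1,2-diol, OCCO
Why: Acid-catalysed addition of the diol to the enol ether with loss of methanol (transketalisation) masks the future C3a ketone as a dioxolane while the C6=C7 alkene stays out of conjugation.

Step 3
Reactants: 3 rac-1,4-dioxaspiro[4.5]dec-7-ene-6-carboxylic acid
Product: 4 1-phenylethylammonium (6R)-1,4-dioxaspiro[4.5]dec-7-ene-6-carboxylate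
Conditions: PhCH(CH3)NH2 (0.55 equiv, used as whichever enantiomer crystallises with the (6R)-acid), EtOAc–EtOH, crystallise and recrystallise
Reagents that add atoms: 1-phenylethylamine, CC(N)c1ccccc1
Why: Classical resolution by crystallisation of a diastereomeric ammonium salt should deliver the (6R)-acid, whose stereocentre (future C7a) is a disposable controller for step 7.

Step 4
Reactants: 4 1-phenylethylammonium (6R)-1,4-dioxaspiro[4.5]dec-7-ene-6-carboxylate
Product: 6 tert-butyl (6R)-1,4-dioxaspiro[4.5]dec-7-ene-6-carboxylate, via free acid 5 (not isolated)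
Conditions: 10% aq. citric acid/EtOAc; then Cl3CC(=NH)OtBu (2 equiv), cyclohexane–CH2Cl2, rt
Reagents that add atoms: tert-butyl 2,2,2-trichloroacetimidate, CC(C)(C)OC(=N)C(Cl)(Cl)Cl
Why: The liberated acid protonates the imidate and is esterified by tert-butyl transfer without added acid, giving a base- and nucleophile-resistant ester with ketal and stereocentre untouched.

Step 5
Reactants: 7 glyoxylic acid monohydrate; 8 5-(benzyloxy)pentanal
Product: 9 rac-4-[3-(benzyloxy)propyl]-5-hydroxyfuran-2(5H)-one
Conditions: morpholine·HCl (1 equiv), dioxane–H2O, reflux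
Reagents that add atoms: none
Why: Amine-salt-mediated aldol (Mannich-type) condensation of the aldehyde α-carbon with glyoxylic acid followed by lactol closure is the standard route to 4-alkyl-5-hydroxybutenolides; the C3' centre is racemic here and fixed in step 6.

Step 6
Reactants: 9 rac-4-[3-(benzyloxy)propyl]-5-hydroxyfuran-2(5H)-one; 10 (1R,2S,5R)-(−)-menthol
Product: 11 (5S)-4-[3-(benzyloxy)propyl]-5-{[(1R,2S,5R)-5-methyl-2-(propan-2-yl)cyclohexyl]oxy}furan-2(5H)-one
Conditions: camphorsulfonic acid (cat.), toluene, reflux (Dean–Stark); separate the (5S) epimer, re-equilibrate the (5R) epimer under the same acid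
Reagents that add atoms: none
Why: Fischer-type acetalisation of the pseudo-acid gives two C5 epimers that are diastereomers, so the (5S) epimer can be separated and the other recycled through the oxocarbenium ion.

Step 7
Reactants: 6 tert-butyl (6R)-1,4-dioxaspiro[4.5]dec-7-ene-6-carboxylate (1.5 equiv); 11 (5S)-menthyloxy butenolide
Product: 12 exo head-to-tail cyclobutane adduct (menthyl acetal γ-lactone on one face; ring B with dioxolane ketal and tert-butyl ester on the other; 3-(benzyloxy)propyl on C3a', H on C7a')
Conditions: hν (300 nm, Pyrex), acetone, −20 °C, degassed; excess 6 recovered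
Reagents that add atoms: none
Why: In this acetone-sensitised enone-type [2+2] photocycloaddition the triplet butenolide should add to the cis alkene of 6 on its face anti to the menthyloxy group, 6 should react anti to its ester, and ring B should lie exo (away from the lactone); for that topology both anti faces can be used together only in the head-to-tail sense joining C7 to C3a' and C6 to C7a', which sets all four cyclobutane centres.

Step 8
Reactants: 12 cyclobutane adduct
Product: 13 bis(benzyl ether) (benzyloxymethyl on C7a')
Conditions: LiN(SiMe3)2 (1.15 equiv), THF, −78 °C; BnOCH2Cl (1.5 equiv), DMPU, −78 to −30 °C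
Reagents that add atoms: benzyl chloromethyl ether, ClCOCc1ccccc1
Why: The lactone α-H is far more acidic than the hindered tert-butyl ester α-H, and the enolate of the cis-fused 3-oxabicyclo[3.2.0]heptanone can be alkylated only on its exo face, so the future C7' enters with retention, cis to the C3a' arm and syn to ring B.

Step 9
Reactants: 13 bis(benzyl ether)
Product: 14 diol (CH2OH on C7a', 3-hydroxypropyl on C3a')
Conditions: H2 (1 atm), Pd(OH)2/C, EtOAc, rt
Reagents that add atoms: none
Why: Hydrogenolysis removes both benzyl ethers at a stage where no alkene is present.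

Step 10
Reactants: 14 diol
Product: 15 dialdehyde (C7' formyl on C7a', C6' formyl at the end of the C3a' arm)
Conditions: Dess–Martin periodinane (2.6 equiv), CH2Cl2, 0 °C to rt
Reagents that add atoms: none
Why: Dess–Martin oxidation of both primary alcohols gives the dialdehyde; the C7' aldehyde sits on a quaternary carbon and can neither enolise nor epimerise.

Step 11
Reactants: 15 dialdehyde
Product: 16 ring C cyclohexene (C6'=C7') with menthyl acetal lactone, ketal and tert-butyl ester intact
Conditions: TiCl3(DME)1.5, Zn–Cu couple, DME, reflux; 15 added by syringe pump over 30 h (high dilution)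
Reagents that add atoms: none
Why: Low-valent titanium transfers single electrons to both aldehydes, and the two ketyl radicals couple on the metal to a titanium pinacolate that is deoxygenated at reflux to the alkene C6'=C7' (McMurry coupling). The closest known reaction type is the intramolecular McMurry cyclisation of 1,6-dialdehydes to cyclohexenes in the presence of esters and acetals. Ring C closes in a six-membered mode by joining two exocyclic carbonyl carbons, so both alkene carbons become endocyclic and the cis ring alkene is the only possible geometry. No stereocentre is formed, and because C3a' and C7a' are quaternary neither aldehyde epimerisation nor later alkene migration is possible. The step needs aldehyde–aldehyde coupling to beat coupling with the lactone or ester carbonyls and intermolecular pinacol formation: the fused lactone D holds the two arms cis on one cyclobutane face, aldehydes are reduced much faster than esters, and slow addition keeps the dialdehyde dilute. Both carbons are acceptor positions of the C1'–C7a'–C3a'–C3' unit, so their union requires exactly this reductive polarity reversal.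

Step 12
Reactants: 16 ring C cyclohexene with menthyl acetal lactone
Product: 18 alkynoic acid (ethynyl C3'≡C8'H on C3a', CO2H on C7a'), via aldehyde acid 17 (not isolated)
Conditions: LiOH (3 equiv), THF–H2O, rt; then MeOH, K2CO3, MeC(O)C(N2)P(O)(OMe)2, rt; aq. HCl work-up
Reagents that add atoms: lithium hydroxide, [Li+].[OH-]; dimethyl (1-diazo-2-oxopropyl)phosphonate (Ohira–Bestmann reagent), CC(=O)C(=[N+]=[N-])P(=O)(OC)OC
Why: Hydroxide opens the pseudo-ester at C1' (the hemiacetal collapses with loss of menthol) and Seyferth–Gilbert homologation with the Ohira–Bestmann reagent turns the non-enolisable C3' aldehyde into the terminal alkyne, erasing the auxiliary centre while the hindered tert-butyl ester survives.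

Step 13
Reactants: 18 alkynoic acid
Product: 19 (E)-iodomethylene enol lactone (ring D closed)
Conditions: I2 (2 equiv), NaHCO3 (3 equiv), MeCN, 0 °C, dark
Reagents that add atoms: iodine, II
Why: 5-exo-dig iodolactonisation adds carboxylate oxygen and iodine anti across the alkyne, giving the E-iodide (I trans to O); the alkyne is the only π bond the carboxylate can reach in an exo mode.

Step 14
Reactants: 19 (E)-iodomethylene enol lactone
Product: 20 (E)-butylidene enol lactone (ring B still as ketal tert-butyl ester)
Conditions: n-PrZnBr (2.5 equiv), PdCl2(dppf) (5 mol%), THF, rt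
Reagents that add atoms: n-propylzinc bromide, CCC[Zn]Br
Why: Negishi coupling of the alkenyl iodide proceeds with retention of alkene geometry, placing propyl trans to the ring oxygen (E) as in ring D of the target.

Step 15
Reactants: 20 (E)-butylidene enol lactone
Product: 21 β-keto ester (C3a ketone, tert-butyl ester on C7a; keto/enol and C7a epimers)
Conditions: PPTS (0.3 equiv), acetone–H2O (9:1), 55 °C
Reagents that add atoms: water, O
Why: Mild acid hydrolysis of the dioxolane releases the β-keto ester while the enol lactone and the tert-butyl ester should survive.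

Step 16
Reactants: 21 β-keto ester
Product: 22 enol triflate (C7a=C3a–OTf)
Conditions: Tf2O (1.3 equiv), iPr2NEt (1.5 equiv), CH2Cl2, −78 °C
Reagents that add atoms: trifluoromethanesulfonic anhydride, O=S(=O)(OS(=O)(=O)C(F)(F)F)C(F)(F)F
Why: O-sulfonylation of the β-keto ester enol gives the conjugated enol triflate, fixing the C7a=C3a double bond and erasing the disposable C7a centre.

Step 17
Reactants: 22 enol triflate; 23 1-pentyne
Product: 24 enyne tert-butyl ester
Conditions: PdCl2(PPh3)2 (5 mol%), CuI (10 mol%), iPr2NEt, DMF, rt
Reagents that add atoms: none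
Why: Sonogashira coupling of the electron-poor enol triflate with the terminal alkyne installs C3, C8 and the propyl end; the tertiary amine base spares the enol lactone.

Step 18
Reactants: 24 enyne tert-butyl ester
Product: 26 target (3Z,3'E)-dimer CNP0371639.1, via enyne acid 25 (not isolated)
Conditions: TFA–CH2Cl2 (1:4), 0 °C; evaporate; AgNO3 (10 mol%), acetone, rt, dark
Reagents that add atoms: none
Why: Acidolysis of the tert-butyl ester (loss of isobutene) and silver-catalysed 5-exo-dig cycloisomerisation of the (Z)-2-en-4-ynoic acid (anti oxy-metalation, then protodemetalation) should give the Z-butylidene butenolide ring A.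

Compound list
1 | 2-methoxybenzoic acid | COc1ccccc1C(=O)O | starting material
2 | rac-2-methoxycyclohexa-2,5-diene-1-carboxylic acid | COC1=CCC=CC1C(=O)O | intermediate
3 | rac-1,4-dioxaspiro[4.5]dec-7-ene-6-carboxylic acid | OC(=O)C1C=CCCC12OCCO2 | intermediate
4 | 1-phenylethylammonium (6R)-1,4-dioxaspiro[4.5]dec-7-ene-6-carboxylate (configuration of the single amine enantiomer not encoded in the SMILES here or in step 3) | CC([NH3+])c1ccccc1.[O-]C(=O)[C@@H]1C=CCCC12OCCO2 | intermediate
5 | (6R)-1,4-dioxaspiro[4.5]dec-7-ene-6-carboxylic acid | OC(=O)[C@@H]1C=CCCC12OCCO2 | intermediate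
6 | tert-butyl (6R)-1,4-dioxaspiro[4.5]dec-7-ene-6-carboxylate | CC(C)(C)OC(=O)[C@@H]1C=CCCC12OCCO2 | intermediate
7 | glyoxylic acid monohydrate | OC(O)C(=O)O | starting material
8 | 5-(benzyloxy)pentanal | O=CCCCCOCc1ccccc1 | starting material
9 | rac-4-[3-(benzyloxy)propyl]-5-hydroxyfuran-2(5H)-one | O=C1C=C(CCCOCc2ccccc2)C(O)O1 | intermediate
10 | (1R,2S,5R)-(−)-menthol | CC(C)[C@@H]1CC[C@@H](C)C[C@H]1O | starting material
11 | (5S)-4-[3-(benzyloxy)propyl]-5-[(1R,2S,5R)-menthyloxy]furan-2(5H)-one | O=C1C=C(CCCOCc2ccccc2)[C@@H](O[C@@H]2C[C@H](C)CC[C@H]2C(C)C)O1 | intermediate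
12 | exo head-to-tail cyclobutane adduct (ring B ketal tert-butyl ester; menthyl acetal lactone; 3-(benzyloxy)propyl on C3a'; H on C7a') | CC(C)(C)OC(=O)[C@H]2C4(OCCO4)CC[C@H]1[C@@H]2[C@@]2(CCCOCc5ccccc5)[C@@H]1C(=O)O[C@@H]2O[C@@H]4C[C@H](C)CC[C@H]4C(C)C | intermediate
13 | bis(benzyl ether) (benzyloxymethyl on C7a') | CC(C)(C)OC(=O)[C@H]2C4(OCCO4)CC[C@H]1[C@@H]2[C@@]2(CCCOCc5ccccc5)[C@]1(COCc5ccccc5)C(=O)O[C@@H]2O[C@@H]4C[C@H](C)CC[C@H]4C(C)C | intermediate
14 | diol (hydroxymethyl on C7a', 3-hydroxypropyl on C3a') | CC(C)(C)OC(=O)[C@H]2C4(OCCO4)CC[C@H]1[C@@H]2[C@@]2(CCCO)[C@]1(CO)C(=O)O[C@@H]2O[C@@H]4C[C@H](C)CC[C@H]4C(C)C | intermediate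
15 | dialdehyde (formyl on C7a', 3-oxopropyl on C3a') | CC(C)(C)OC(=O)[C@H]2C4(OCCO4)CC[C@H]1[C@@H]2[C@@]2(CCC=O)[C@]1(C=O)C(=O)O[C@@H]2O[C@@H]4C[C@H](C)CC[C@H]4C(C)C | intermediate
16 | ring C cyclohexene (C6'=C7') with menthyl acetal lactone | CC(C)(C)OC(=O)[C@H]2C4(OCCO4)CC[C@H]1[C@@H]2[C@@]23CCC=C[C@@]12C(=O)O[C@@H]3O[C@@H]4C[C@H](C)CC[C@H]4C(C)C | intermediate
17 | aldehyde acid (formyl on C3a', CO2H on C7a') | CC(C)(C)OC(=O)[C@H]2C4(OCCO4)CC[C@H]1[C@@H]2[C@@]2(C=O)CCC=C[C@@]12C(=O)O | intermediate
18 | alkynoic acid (ethynyl on C3a', CO2H on C7a') | CC(C)(C)OC(=O)[C@H]2C4(OCCO4)CC[C@H]1[C@@H]2[C@@]2(C#C)CCC=C[C@@]12C(=O)O | intermediate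
19 | (E)-iodomethylene enol lactone | CC(C)(C)OC(=O)[C@H]2C4(OCCO4)CC[C@H]1[C@@H]2[C@@]23CCC=C[C@@]12C(=O)O/C3=C/I | intermediate
20 | (E)-butylidene enol lactone with ring B ketal ester | CC(C)(C)OC(=O)[C@H]2C4(OCCO4)CC[C@H]1[C@@H]2[C@@]23CCC=C[C@@]12C(=O)O/C3=C/CCC | intermediate
21 | β-keto tert-butyl ester (C7a epimers and enol) | CC(C)(C)OC(=O)C2C(=O)CC[C@H]1[C@@H]2[C@@]23CCC=C[C@@]12C(=O)O/C3=C/CCC | intermediate
22 | enol triflate | CC(C)(C)OC(=O)C2=C(OS(=O)(=O)C(F)(F)F)CC[C@H]1[C@@H]2[C@@]23CCC=C[C@@]12C(=O)O/C3=C/CCC | intermediate
23 | 1-pentyne | CCCC#C | starting material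
24 | enyne tert-butyl ester | CC(C)(C)OC(=O)C2=C(C#CCCC)CC[C@H]1[C@@H]2[C@@]23CCC=C[C@@]12C(=O)O/C3=C/CCC | intermediate
25 | enyne acid | OC(=O)C2=C(C#CCCC)CC[C@H]1[C@@H]2[C@@]23CCC=C[C@@]12C(=O)O/C3=C/CCC | intermediate
26 | target CNP0371639.1, (3Z,3'E) cyclobutane-linked ligustilide dimer | CCC/C=C1\OC(=O)C2=C1CC[C@H]1[C@@H]2[C@@]23CCC=C[C@@]12C(=O)O/C3=C/CCC | target

Total steps: 18. Longest linear sequence: 16 (steps 1–4 and 7–18; steps 5–6 form the second branch).

Steps most likely to fail

Step 7. The cycloaddition may run head-to-head or endo, or with incomplete facial control, because the arm-bearing carbon C3a' has to bond to the more hindered alkene carbon C7 and the biradical may revert instead of closing. The fallback sets out from 11 (with 6) and comes back at 13. Bromination of 11 at C3 (Br2, then Et3N) should give the 3-bromobutenolide F1. Stille coupling with Bu3SnCH2OBn (Pd(PPh3)4, CuI, dioxane, 90 °C) should give the tetrasubstituted butenolide F2. Irradiation of F2 with 6 under the conditions of step 7 should give 13 directly. Both alkene carbons are then equally substituted, so the orientation rests on the matched faces alone, both quaternary centres arise in the cycloaddition, and step 8 is not needed.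

Step 11. The pinacolate may stall before deoxygenation, and electron transfer to the acyloxy acetal or intermolecular coupling may consume material. The fallback sets out from 15 and comes back at 16. Twofold Wittig methylenation of 15 (Ph3P=CH2, THF, −78 °C) should give the diene F3, and ring-closing metathesis with the second-generation Grubbs catalyst (CH2Cl2, 40 °C) would join the same two carbons with loss of ethene. This replaces the reductive coupling by an alkylidene exchange.

Step 8. Proton transfer and O-alkylation may outrun C–C bond formation at an enolate carbon flanked by the quaternary C3a'. The fallback sets out from 12 and comes back at 14. The same enolate is added to monomeric formaldehyde (carbonyl addition instead of substitution, with the smallest electrophile) to give the hydroxymethyl lactone F4. Hydrogenolysis of the remaining benzyl ether (H2, Pd(OH)2/C, EtOAc) should give 14.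

Further compounds
F1 | step 7 | (5S)-4-[3-(benzyloxy)propyl]-3-bromo-5-[(1R,2S,5R)-menthyloxy]furan-2(5H)-one | O=C1C(Br)=C(CCCOCc2ccccc2)[C@@H](O[C@@H]2C[C@H](C)CC[C@H]2C(C)C)O1
F2 | step 7 | (5S)-3-[(benzyloxy)methyl]-4-[3-(benzyloxy)propyl]-5-[(1R,2S,5R)-menthyloxy]furan-2(5H)-one | O=C1C(COCc2ccccc2)=C(CCCOCc2ccccc2)[C@@H](O[C@@H]2C[C@H](C)CC[C@H]2C(C)C)O1
F3 | step 11 | diene (vinyl on C7a', but-3-enyl on C3a') | CC(C)(C)OC(=O)[C@H]2C4(OCCO4)CC[C@H]1[C@@H]2[C@@]2(CCC=C)[C@]1(C=C)C(=O)O[C@@H]2O[C@@H]4C[C@H](C)CC[C@H]4C(C)C
F4 | step 8 | hydroxymethyl lactone (CH2OH on C7a', 3-(benzyloxy)propyl on C3a') | CC(C)(C)OC(=O)[C@H]2C4(OCCO4)CC[C@H]1[C@@H]2[C@@]2(CCCOCc5ccccc5)[C@]1(CO)C(=O)O[C@@H]2O[C@@H]4C[C@H](C)CC[C@H]4C(C)C
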